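**Retrosynthetic overview**
- The target comes from global fluoride desilylation of its tetrakis-TBS ether.
- Key step: the benzylic CH2–CH= bond and the (E)-trisubstituted alkene are made together. A terminal alkyne that already carries the (R)-carbinol undergoes Zr-catalysed methylalumination, and the alkenylalane is coupled with a benzylic chloride under Pd catalysis. This replaces the usual aryl geranylation followed by late oxidation of the terminal alkene.
- The (R)-stereocentre is set early by CBS reduction of an isopropenyl ketone made from pent-4-ynoic acid by the Weinreb route.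
- The benzylic carbon is the formyl carbon of 2-bromo-4,6-dimethoxybenzaldehyde. The biaryl bond comes from direct C2–H arylation of intact 6-methoxybenzofuran (no Sonogashira/annulation), followed by Me→TBS exchange, reduction and chlorination.
- Ring order: no ring is built. The benzofuran (benzo ring A, furan ring B) and the resorcinol ring C are bought intact and joined first; the side chain is attached last.

Assumption: the SMILES is read as the (6R)-alcohol with a (2E)-alkene, and pent-4-ynoic acid, 6-methoxy-1-benzofuran and 2-bromo-4,6-dimethoxybenzaldehyde are taken as catalogue compounds.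

**Route**

Step 1
Reactants: 1 pent-4-ynoic acid
Product: 3 N-methoxy-N-methylpent-4-ynamide, via pent-4-ynoyl imidazolide 2 (not isolated)
Conditions: CDI, CH2Cl2, rt, 1 h; then MeNH(OMe)·HCl, rt
Reagents that add atoms: N,O-dimethylhydroxylamine hydrochloride, CNOC.Cl
Why: Weinreb amide formation by aminolysis of the acyl imidazolide, which is mild enough to leave the terminal alkyne untouched.

Step 2
Reactants: 3 N-methoxy-N-methylpent-4-ynamide
Product: 4 2-methylhept-1-en-6-yn-3-one
Conditions: CH2=C(CH3)MgBr (2.2 equiv), THF, −20 → 0 °C; inverse quench into cold 1 M aq. HCl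
Reagents that add atoms: isopropenylmagnesium bromide, C=C(C)[Mg]Br
Why: Weinreb ketone synthesis, in which the chelated tetrahedral adduct prevents over-addition and the enone is released only in the acidic quench, where the liberated amine is protonated and cannot add back.

Step 3
Reactants: 4 2-methylhept-1-en-6-yn-3-one
Product: 5 (3R)-2-methylhept-1-en-6-yn-3-ol
Conditions: (S)-Me-CBS oxazaborolidine [(S)-1-methyl-3,3-diphenyltetrahydro-1H,3H-pyrrolo[1,2-c][1,3,2]oxazaborole] (0.2 equiv), catecholborane (1.5 equiv), toluene, −78 °C; aq. NaOH wash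
Reagents that add atoms: none
Why: Corey–Bakshi–Shibata reduction, in which the α-branched isopropenyl group acts as the large substituent and the primary alkyl chain as the small one, so the (S)-catalyst delivers hydride to give the (R)-carbinol (the same sense as acetophenone to (R)-1-phenylethanol), while catecholborane at −78 °C does not hydroborate the alkyne or the alkene.

Step 4
Reactants: 5 (3R)-2-methylhept-1-en-6-yn-3-ol
Product: 6 tert-butyldimethyl{[(3R)-2-methylhept-1-en-6-yn-3-yl]oxy}silane
Conditions: TBSCl, imidazole, DMF, rt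
Reagents that add atoms: tert-butyldimethylsilyl chloride, CC(C)(C)[Si](C)(C)Cl
Why: Standard O-silylation, which masks the hydroxyl for the organoaluminium step without touching the C–O stereocentre.

Step 5
Reactants: 7 6-methoxy-1-benzofuran (2 equiv); 8 2-bromo-4,6-dimethoxybenzaldehyde
Product: 9 2,4-dimethoxy-6-(6-methoxy-1-benzofuran-2-yl)benzaldehyde
Conditions: Pd(OAc)2 (5 mol %), PCy3·HBF4 (10 mol %), PivOH (30 mol %), K2CO3 (2.5 equiv), DMA, 100 °C
Reagents that add atoms: none
Why: Palladium-catalysed direct C–H arylation by pivalate-assisted concerted metalation–deprotonation at the most acidic benzofuran C2–H, with oxidative addition of the aryl bromide to zerovalent palladium accelerated by the ortho formyl group.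

Step 6
Reactants: 9 2,4-dimethoxy-6-(6-methoxy-1-benzofuran-2-yl)benzaldehyde
Product: 10 2,4-dihydroxy-6-(6-hydroxy-1-benzofuran-2-yl)benzaldehyde
Conditions: BBr3 (6 equiv), CH2Cl2, −78 °C → rt; H2O
Reagents that add atoms: none
Why: Lewis-acid cleavage of the three aryl methyl ethers, done before the acid-sensitive side chain exists; the 2-arylbenzofuran and the donor-deactivated aldehyde tolerate BBr3.

Step 7
Reactants: 10 2,4-dihydroxy-6-(6-hydroxy-1-benzofuran-2-yl)benzaldehyde
Product: 11 2,4-bis(tert-butyldimethylsilyloxy)-6-[6-(tert-butyldimethylsilyloxy)-1-benzofuran-2-yl]benzaldehyde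
Conditions: TBSCl (4.5 equiv), imidazole (9 equiv), DMAP (cat.), DMF, rt → 40 °C
Reagents that add atoms: tert-butyldimethylsilyl chloride, CC(C)(C)[Si](C)(C)Cl
Why: Silylation of all three phenols, giving protecting groups that survive hydride, organoaluminium and palladium chemistry and leave with fluoride under conditions the final allylic alcohol and prenyl-type alkene tolerate.

Step 8
Reactants: 11 the tris-TBS aldehyde
Product: 12 {2,4-bis(tert-butyldimethylsilyloxy)-6-[6-(tert-butyldimethylsilyloxy)-1-benzofuran-2-yl]phenyl}methanol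
Conditions: i-Bu2AlH (1.2 equiv), CH2Cl2, −78 °C; aq. potassium sodium tartrate
Reagents that add atoms: none
Why: Hydride reduction of the aldehyde at low temperature through a non-basic aluminium alkoxide, which avoids migration of the ortho silyl group from the phenol oxygen to the benzylic oxygen.

Step 9
Reactants: 12 the tris-TBS benzylic alcohol
Product: 14 2-[2-(chloromethyl)-3,5-bis(tert-butyldimethylsilyloxy)phenyl]-6-(tert-butyldimethylsilyloxy)-1-benzofuran, via benzylic mesylate 13 (not isolated)
Conditions: MsCl, Et3N, LiCl, THF, 0 °C → rt; filtered through a short silica plug and used at once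
Reagents that add atoms: lithium chloride, [Li+].[Cl-]
Why: Mesylation followed by nucleophilic substitution with chloride at an electron-rich, strongly activated benzylic position under non-acidic conditions that keep the aryl silyl ethers.

Step 10
Reactants: 6 the (3R)-TBS ether of the enynol (1.3 equiv); 14 the benzylic chloride
Product: 16 tetrakis-TBS ether of the target (3R,6E side chain), via (E)-alkenyldimethylalane 15 (not isolated)
Conditions: 6, AlMe3 (2.6 equiv), Cp2ZrCl2 (0.3 equiv), CH2Cl2, 0 °C → rt; volatiles (excess AlMe3) removed in vacuo; then 14, Pd(PPh3)4 (5 mol %), THF, 0 °C → rt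
Reagents that add atoms: trimethylaluminium, C[Al](C)C
Why: Negishi zirconium-catalysed carboalumination adds Me and Al syn across the terminal alkyne with Me on the internal carbon, and zerovalent palladium then inserts into the benzylic C–Cl bond and couples the alkenylalane with retention (Negishi-type alkenyl–benzyl cross-coupling), so the alkene is formed E only and the already set (R)-carbinol is a spectator.

Step 11
Reactants: 16 the tetrakis-TBS ether
Product: 17 4-[(2E,6R)-6-hydroxy-3,7-dimethylocta-2,7-dien-1-yl]-5-(6-hydroxy-1-benzofuran-2-yl)benzene-1,3-diol (CNP0264263.1)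
Conditions: Bu4NF (6 equiv), THF, 0 °C → rt, argon; pH 7 phosphate buffer work-up
Reagents that add atoms: none
Why: Fluoride-driven desilylation removes the three aryl silyl ethers and the secondary allylic silyl ether in one operation without acid, which avoids chroman formation and allylic ionisation.

**Compound list**

1 | pent-4-ynoic acid | C#CCCC(=O)O | starting material
2 | 1-(1H-imidazol-1-yl)pent-4-yn-1-one (pent-4-ynoyl imidazolide, formed in the flask) | C#CCCC(=O)n1ccnc1 | intermediate
3 | N-methoxy-N-methylpent-4-ynamide | C#CCCC(=O)N(C)OC | intermediate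
4 | 2-methylhept-1-en-6-yn-3-one | C=C(C)C(=O)CCC#C | intermediate
5 | (3R)-2-methylhept-1-en-6-yn-3-ol | C=C(C)[C@H](O)CCC#C | intermediate
6 | tert-butyldimethyl{[(3R)-2-methylhept-1-en-6-yn-3-yl]oxy}silane | C=C(C)[C@H](O[Si](C)(C)C(C)(C)C)CCC#C | intermediate
7 | 6-methoxy-1-benzofuran | COc1ccc2ccoc2c1 | starting material
8 | 2-bromo-4,6-dimethoxybenzaldehyde | O=Cc1c(Br)cc(OC)cc1OC | starting material
9 | 2,4-dimethoxy-6-(6-methoxy-1-benzofuran-2-yl)benzaldehyde | O=Cc1c(OC)cc(OC)cc1-c1cc2ccc(OC)cc2o1 | intermediate
10 | 2,4-dihydroxy-6-(6-hydroxy-1-benzofuran-2-yl)benzaldehyde | O=Cc1c(O)cc(O)cc1-c1cc2ccc(O)cc2o1 | intermediate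
11 | 2,4-bis(tert-butyldimethylsilyloxy)-6-[6-(tert-butyldimethylsilyloxy)-1-benzofuran-2-yl]benzaldehyde | O=Cc1c(O[Si](C)(C)C(C)(C)C)cc(O[Si](C)(C)C(C)(C)C)cc1-c1cc2ccc(O[Si](C)(C)C(C)(C)C)cc2o1 | intermediate
12 | {2,4-bis(tert-butyldimethylsilyloxy)-6-[6-(tert-butyldimethylsilyloxy)-1-benzofuran-2-yl]phenyl}methanol | OCc1c(O[Si](C)(C)C(C)(C)C)cc(O[Si](C)(C)C(C)(C)C)cc1-c1cc2ccc(O[Si](C)(C)C(C)(C)C)cc2o1 | intermediate
13 | methanesulfonate of 12 (formed in the flask) | CS(=O)(=O)OCc1c(O[Si](C)(C)C(C)(C)C)cc(O[Si](C)(C)C(C)(C)C)cc1-c1cc2ccc(O[Si](C)(C)C(C)(C)C)cc2o1 | intermediate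
14 | 2-[2-(chloromethyl)-3,5-bis(tert-butyldimethylsilyloxy)phenyl]-6-(tert-butyldimethylsilyloxy)-1-benzofuran | ClCc1c(O[Si](C)(C)C(C)(C)C)cc(O[Si](C)(C)C(C)(C)C)cc1-c1cc2ccc(O[Si](C)(C)C(C)(C)C)cc2o1 | intermediate
15 | [(1E,5R)-5-(tert-butyldimethylsilyloxy)-2,6-dimethylhepta-1,6-dien-1-yl]dimethylalumane (formed in the flask) | C=C(C)[C@H](O[Si](C)(C)C(C)(C)C)CC/C(C)=C/[Al](C)C | intermediate
16 | tert-butyl{[(3R,6E)-8-{2,4-bis(tert-butyldimethylsilyloxy)-6-[6-(tert-butyldimethylsilyloxy)-1-benzofuran-2-yl]phenyl}-2,6-dimethylocta-1,6-dien-3-yl]oxy}dimethylsilane | C=C(C)[C@H](O[Si](C)(C)C(C)(C)C)CC/C(C)=C/Cc1c(O[Si](C)(C)C(C)(C)C)cc(O[Si](C)(C)C(C)(C)C)cc1-c1cc2ccc(O[Si](C)(C)C(C)(C)C)cc2o1 | intermediate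
17 | 4-[(2E,6R)-6-hydroxy-3,7-dimethylocta-2,7-dien-1-yl]-5-(6-hydroxy-1-benzofuran-2-yl)benzene-1,3-diol | C=C(C)[C@H](O)CC/C(C)=C/Cc1c(O)cc(O)cc1-c1cc2ccc(O)cc2o1 | target

**Totals**

Total step count: 11. Longest linear sequence: 7 steps (steps 5–11, from 7 and 8 to 17); the side-chain branch is 4 steps (steps 1–4) before it converges in step 10.

**Three steps most likely to fail**

Step 10 (carboalumination and benzylic coupling in one pot). The electron-rich benzylic chloride 14 can be ionised or methylated by residual Lewis-acidic aluminium species, and it can homocouple. The fallback sets out from 6 and 14 and comes back at 16, and it reverses the polarity of the coupling. Compound 6 is carboaluminated as before to alane 15, which is quenched with I2 (THF, −30 °C) to give the isolable tert-butyl{[(3R,6E)-7-iodo-2,6-dimethylhepta-1,6-dien-3-yl]oxy}dimethylsilane F1. Chloride 14 is stirred with Zn dust and LiCl (THF, rt) to give the benzylic zinc chloride F2. A Negishi coupling of F2 with F1 (Pd(PPh3)4, THF, rt) then gives 16 with the E geometry carried over from F1, and no aluminium reagent ever meets the benzylic chloride.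

Step 5 (direct C–H arylation). Conversion may be low, or C2/C3 mixtures and diarylation may appear with the electron-rich benzofuran. The fallback sets out from 7 and comes back at 9, and it replaces C–H activation by a boron cross-coupling. Compound 7 is borylated at C2 ([Ir(OMe)(cod)]2, 4,4'-di-tert-butyl-2,2'-bipyridine, B2pin2, THF, 60 °C) to give 2-(6-methoxy-1-benzofuran-2-yl)-4,4,5,5-tetramethyl-1,3,2-dioxaborolane F3. Suzuki–Miyaura coupling of F3 with 8 (PdCl2(dppf), K3PO4, dioxane/H2O, 80 °C) then gives 9.

Step 3 (CBS reduction). The enantiomeric excess may be insufficient if the isopropenyl and alkyl groups are not differentiated well enough. The fallback sets out from 4 and comes back at 5, and it replaces asymmetric reduction by a kinetic resolution. Compound 4 is reduced under Luche conditions (NaBH4, CeCl3·7H2O, MeOH, 0 °C) to racemic 2-methylhept-1-en-6-yn-3-ol F4. F4 is then resolved by Sharpless epoxidation (Ti(OiPr)4, L-(+)-diisopropyl tartrate, t-BuOOH 0.6 equiv, 4 Å sieves, CH2Cl2, −20 °C). The fast-reacting (S)-enantiomer is consumed as the erythro epoxy alcohol (1S)-1-[(2R)-2-methyloxiran-2-yl]pent-4-yn-1-ol F5, and unreacted (R)-alcohol 5 is recovered in high enantiomeric purity (at most 50 % yield) and separated by chromatography.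

**Further compounds**

F1 | step 10 | tert-butyl{[(3R,6E)-7-iodo-2,6-dimethylhepta-1,6-dien-3-yl]oxy}dimethylsilane | C=C(C)[C@H](O[Si](C)(C)C(C)(C)C)CC/C(C)=C/I
F2 | step 10 | ({2,4-bis(tert-butyldimethylsilyloxy)-6-[6-(tert-butyldimethylsilyloxy)-1-benzofuran-2-yl]phenyl}methyl)zinc chloride | Cl[Zn]Cc1c(O[Si](C)(C)C(C)(C)C)cc(O[Si](C)(C)C(C)(C)C)cc1-c1cc2ccc(O[Si](C)(C)C(C)(C)C)cc2o1
F3 | step 5 | 2-(6-methoxy-1-benzofuran-2-yl)-4,4,5,5-tetramethyl-1,3,2-dioxaborolane | COc1ccc2cc(B3OC(C)(C)C(C)(C)O3)oc2c1
F4 | step 3 | racemic 2-methylhept-1-en-6-yn-3-ol | C=C(C)C(O)CCC#C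
F5 | step 3 | (1S)-1-[(2R)-2-methyloxiran-2-yl]pent-4-yn-1-ol | C#CCC[C@H](O)[C@@]1(C)CO1
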